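**Retrosynthetic overview**
1. The target is (3R)-7,4'-dihydroxy-6,3'-diprenylisoflavanone, and the last event is only the removal of two silyl ethers under non-enolising conditions.
2. The key disconnection is C3 (ring C)–C1' (ring B). A racemic 3-bromochroman-4-one (rings A and C, C6 prenyl in place) is arylated by a ring B arylzinc iodide (C3' prenyl in place) in a stereoconvergent nickel/pybox Negishi coupling. This one operation joins the halves, erases the bromide configuration and writes the only stereocentre without base.
3. Enabling feature: C3 is alpha to the C4 carbonyl, which is conjugated with ring A, so a C3–Br bond of either configuration collapses to one planar, delocalised radical. Ring C keeps the C2–O1 bond out of syn alignment with a C3–Ni bond. C1' is para to the C4' oxygen and has C–H on both sides (C2', C6'), so the arylzinc is unhindered.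
4. The C6 prenyl group comes from iodination and Stille coupling. The C3' prenyl group comes from ortho-C-alkylation of a phenoxide whose para position carries the bromine that later becomes zinc.
5. No ring is built: rings A and C arrive together in 7-hydroxychroman-4-one, and ring B arrives in 4-bromophenol.

Key step: step 7

Remark: C3 of the target is (R) (CIP order C4 > C2 > C1' > H); the sense of induction of the pybox ligand on a ring-fused bromoketone cannot be assigned in advance, so a pilot run settles the choice of ligand enantiomer in step 7.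

**Step 1**
Reactants: 1 7-hydroxychroman-4-one
Product: 2 7-hydroxy-6-iodochroman-4-one
Conditions: NIS (1.0 equiv), TsOH·H2O (cat.), MeCN, 0 °C to rt, dark
Reagents that add atoms: N-iodosuccinimide, O=C1CCC(=O)N1I
Why: Electrophilic aromatic iodination should go to C6, which is ortho to the C7 hydroxyl and para to O1 and is less crowded than C8 between two oxygen substituents.

**Step 2**
Reactants: 2 7-hydroxy-6-iodochroman-4-one
Product: 3 7-(tert-butyldimethylsilyloxy)-6-iodochroman-4-one
Conditions: TBSCl, imidazole, DMF, rt
Reagents that add atoms: tert-butyldimethylsilyl chloride, CC(C)(C)[Si](C)(C)Cl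
Why: Imidazole-promoted silyl ether formation masks the acidic phenol that would otherwise quench the organozinc reagent of step 7.

**Step 3**
Reactants: 3 7-(tert-butyldimethylsilyloxy)-6-iodochroman-4-one; 4 tributyl(3-methylbut-2-en-1-yl)stannane
Product: 5 7-(tert-butyldimethylsilyloxy)-6-(3-methylbut-2-en-1-yl)chroman-4-one
Conditions: Pd(PPh3)4 (5 mol %), DMF, 90 °C
Reagents that add atoms: tributyl(3-methylbut-2-en-1-yl)stannane 4, CCCC[Sn](CCCC)(CCCC)CC=C(C)C
Why: In this Stille coupling of an aryl iodide with an allylic stannane, reductive elimination from the less hindered sigma-prenyl palladium species should give the linear prenyl arene, and ketone and silyl ether are inert under the neutral conditions.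

**Step 4**
Reactants: 5 7-(tert-butyldimethylsilyloxy)-6-(3-methylbut-2-en-1-yl)chroman-4-one
Product: 7 rac-3-bromo-7-(tert-butyldimethylsilyloxy)-6-(3-methylbut-2-en-1-yl)chroman-4-one, via silyl enol ether 6 (not isolated)
Conditions: TMSOTf, Et3N, CH2Cl2, 0 °C; pentane, filter off salts, concentrate; then NBS (1.0 equiv), THF, −78 °C
Reagents that add atoms: N-bromosuccinimide, O=C1CCC(=O)N1Br; trimethylsilyl trifluoromethanesulfonate, C[Si](C)(C)OS(=O)(=O)C(F)(F)F (its silyl group stays only in 6)
Why: Soft enolisation followed by electrophilic alpha-bromination of the silyl enol ether should touch only C3, because the enol ether is far more nucleophilic than the prenyl alkene or ring A, amine is removed first so that HBr is not lost to the chromone, and the new stereocentre is deliberately racemic.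

**Step 5**
Reactants: 8 4-bromophenol; 9 1-bromo-3-methylbut-2-ene (prenyl bromide)
Product: 10 4-bromo-2-(3-methylbut-2-en-1-yl)phenol
Conditions: NaH (1.0 equiv), toluene, 0 °C; then 9, rt
Reagents that add atoms: prenyl bromide 9, CC(C)=CCBr
Why: In this ortho-C-alkylation of a sodium phenoxide in a non-polar solvent, the tight ion pair shields oxygen, the ortho carbon attacks the primary allylic bromide and the ring rearomatises, while bromine blocks the para position.

**Step 6**
Reactants: 10 4-bromo-2-(3-methylbut-2-en-1-yl)phenol
Product: 11 [4-bromo-2-(3-methylbut-2-en-1-yl)phenoxy](tert-butyl)dimethylsilane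
Conditions: TBSCl, imidazole, DMF, rt
Reagents that add atoms: tert-butyldimethylsilyl chloride, CC(C)(C)[Si](C)(C)Cl
Why: Standard phenol silylation gives a protecting group that tolerates magnesium insertion and transmetallation and sits para to the metal, so no silyl migration can occur.

**Step 7**
Reactants: 7 rac-3-bromo-7-(tert-butyldimethylsilyloxy)-6-(3-methylbut-2-en-1-yl)chroman-4-one; 11 [4-bromo-2-(3-methylbut-2-en-1-yl)phenoxy](tert-butyl)dimethylsilane
Product: 14 (3R)-7-(tert-butyldimethylsilyloxy)-3-[4-(tert-butyldimethylsilyloxy)-3-(3-methylbut-2-en-1-yl)phenyl]-6-(3-methylbut-2-en-1-yl)chroman-4-one, via aryl Grignard reagent 12 (not isolated), via arylzinc iodide 13 (not isolated)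
Conditions: 11 (1.3 equiv), Mg, THF, 45 °C; ZnI2, THF, rt; then 7, NiCl2·dme (5 mol %; dme = MeOCH2CH2OMe), 2,6-bis(cis-4,5-diphenyl-4,5-dihydrooxazol-2-yl)pyridine (6.5 mol %, enantiomer giving 3R), glyme/THF, −30 °C
Reagents that add atoms: magnesium, [Mg]; zinc iodide, I[Zn]I (both appear only in 12 and 13, nothing of them remains in 14)
Why: A monovalent (pybox)nickel species abstracts bromine from either enantiomer of 7 to give one planar C3 radical delocalised into the C4 carbonyl, this radical is captured by the divalent (pybox)nickel aryl formed from 13 by transmetallation, and reductive elimination from the resulting trivalent nickel forges C3–C1'. The closest known reaction type is the nickel/pybox-catalysed stereoconvergent Negishi arylation of racemic secondary alpha-bromo aryl ketones with arylzinc iodides, applied here to a ring-fused member of that class. No ring is closed in this step. The new C3 stereocentre is controlled only by the chiral pybox ligand, because the configuration of the bromide is lost at the radical stage, and the ligand antipode is matched to (R) as stated in the remark. The step needs chemoselectivity for the C(sp3)–Br bond over carbonyl addition, loss of HBr to the chromone and beta-aryloxy elimination, which the weakly basic arylzinc at −30 °C and the ring C geometry (C2–O1 never syn-periplanar to C3–Ni) should secure, while the prenyl alkenes at C6 and C3' are too remote to trap the C3 radical. Since neither base nor fluoride activator is present, the acidic C3–H of 14 should not be enolised and the configuration should persist.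

**Step 8**
Reactants: 14 (3R)-bis(tert-butyldimethylsilyl) ether of the target
Product: 15 (3R)-7-hydroxy-3-[4-hydroxy-3-(3-methylbut-2-en-1-yl)phenyl]-6-(3-methylbut-2-en-1-yl)chroman-4-one (target)
Conditions: Et3N·3HF, THF, 0 °C to rt; pH 7 buffer work-up
Reagents that add atoms: none
Why: Fluoride-mediated cleavage of the two aryl silyl ethers in a weakly acidic, buffered medium should free both phenols without enolising C3 and without protonating the prenyl groups, so the (R) configuration is kept.

**Compound list**
1 | 7-hydroxychroman-4-one | O=C1CCOc2cc(O)ccc12 | starting material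
2 | 7-hydroxy-6-iodochroman-4-one | O=C1CCOc2cc(O)c(I)cc12 | intermediate
3 | 7-(tert-butyldimethylsilyloxy)-6-iodochroman-4-one | O=C1CCOc2cc(O[Si](C)(C)C(C)(C)C)c(I)cc12 | intermediate
4 | tributyl(3-methylbut-2-en-1-yl)stannane | CCCC[Sn](CCCC)(CCCC)CC=C(C)C | starting material
5 | 7-(tert-butyldimethylsilyloxy)-6-(3-methylbut-2-en-1-yl)chroman-4-one | CC(C)=CCc1cc2C(=O)CCOc2cc1O[Si](C)(C)C(C)(C)C | intermediate
6 | 7-(tert-butyldimethylsilyloxy)-6-(3-methylbut-2-en-1-yl)-4-(trimethylsilyloxy)-2H-chromene | CC(C)=CCc1cc2C(O[Si](C)(C)C)=CCOc2cc1O[Si](C)(C)C(C)(C)C | intermediate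
7 | rac-3-bromo-7-(tert-butyldimethylsilyloxy)-6-(3-methylbut-2-en-1-yl)chroman-4-one (racemic) | CC(C)=CCc1cc2C(=O)C(Br)COc2cc1O[Si](C)(C)C(C)(C)C | intermediate
8 | 4-bromophenol | Oc1ccc(Br)cc1 | starting material
9 | 1-bromo-3-methylbut-2-ene (prenyl bromide) | CC(C)=CCBr | starting material
10 | 4-bromo-2-(3-methylbut-2-en-1-yl)phenol | CC(C)=CCc1cc(Br)ccc1O | intermediate
11 | [4-bromo-2-(3-methylbut-2-en-1-yl)phenoxy](tert-butyl)dimethylsilane | CC(C)=CCc1cc(Br)ccc1O[Si](C)(C)C(C)(C)C | intermediate
12 | [4-(tert-butyldimethylsilyloxy)-3-(3-methylbut-2-en-1-yl)phenyl]magnesium bromide | CC(C)=CCc1cc([Mg]Br)ccc1O[Si](C)(C)C(C)(C)C | intermediate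
13 | [4-(tert-butyldimethylsilyloxy)-3-(3-methylbut-2-en-1-yl)phenyl]zinc iodide | CC(C)=CCc1cc([Zn]I)ccc1O[Si](C)(C)C(C)(C)C | intermediate
14 | (3R)-7-(tert-butyldimethylsilyloxy)-3-[4-(tert-butyldimethylsilyloxy)-3-(3-methylbut-2-en-1-yl)phenyl]-6-(3-methylbut-2-en-1-yl)chroman-4-one | CC(C)=CCc1cc([C@@H]2COc3cc(O[Si](C)(C)C(C)(C)C)c(CC=C(C)C)cc3C2=O)ccc1O[Si](C)(C)C(C)(C)C | intermediate
15 | (3R)-7-hydroxy-3-[4-hydroxy-3-(3-methylbut-2-en-1-yl)phenyl]-6-(3-methylbut-2-en-1-yl)chroman-4-one | CC(C)=CCc1cc([C@@H]2COc3cc(O)c(CC=C(C)C)cc3C2=O)ccc1O | target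

**Step count**
Total steps: 8. Longest linear sequence: 6 (steps 1, 2, 3, 4, 7, 8).

**Steps most likely to fail**

**Step 7.**
- Risk: the ligand may discriminate the faces of the ring-fused radical poorly, 7 may lose HBr to the chromone, or the C–Br bond may simply be reduced.
- Route of the fallback: it sets out from ketone 5 and aryl bromide 11 and comes back at 14. Bond formation and stereocontrol are separated.
- Bond formation: palladium-catalysed enolate arylation of the chromanone (Pd2(dba)3, P(t-Bu)3·HBF4, K3PO4, toluene, 90 °C) should give the racemic bis-silyl isoflavanone F1.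
- Stereocontrol: Noyori–Ikariya transfer hydrogenation under dynamic kinetic resolution (RuCl[(R,R)-TsDPEN](p-cymene), HCO2H/Et3N, EtOAc, 40 °C) follows. Et3N keeps C3 racemising while one enantiomer is reduced faster, which should give the cis-(3R,4R)-isoflavan-4-ol F2.
- Sense of induction: by the usual aryl ketone model the (R,R) catalyst delivers the (4R) carbinol, and the cis preference then fixes (3R).
- Return: Dess–Martin oxidation (CH2Cl2, 0 °C) restores the ketone 14 under neutral conditions with C3 untouched.

**Step 8.**
- Risk: fluoride or a liberated phenoxide may partly enolise C3 during silyl cleavage and erode the configuration.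
- Route of the fallback: it sets out from 14 and comes back at 15. The stereocentre is re-set after the robust silyl groups are gone.
- Deprotection: TBAF in THF strips both groups without regard to C3 and gives the racemic diphenol F3.
- Enol ether formation: persilylation (TMSOTf, Et3N, CH2Cl2, 0 °C) gives the tris(trimethylsilyl) enol ether F4.
- Stereocontrol: catalytic enantioselective protonation of this 2-aryl cyclic silyl enol ether uses a 3,3'-diaryl-BINOL-derived N-triflyl thiophosphoramide, with phenol as the stoichiometric proton source, in toluene. It should give the (R)-bis(trimethylsilyl) ether F5.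
- Return: the very labile aryl trimethylsilyl ethers of F5 fall off in methanol with citric acid at 0 °C to give 15.

**Step 1.**
- Risk: the iodinating agent may attack C8, or both ortho positions, instead of C6 alone.
- Route of the fallback: it sets out from 1 and comes back at 5. The halogenation and cross-coupling sequence is dropped.
- Prenylation: direct Friedel–Crafts-type nuclear prenylation with the bulkier allylic cation (2-methylbut-3-en-2-ol, BF3·OEt2, dioxane, rt) should favour the less crowded C6. After chromatographic removal of any C8 isomer it gives 7-hydroxy-6-prenylchroman-4-one F6.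
- Return: silylation (TBSCl, imidazole, DMF) converts F6 into 5.

**Further compounds**
F1 | step 7 | rac-7-(tert-butyldimethylsilyloxy)-3-[4-(tert-butyldimethylsilyloxy)-3-(3-methylbut-2-en-1-yl)phenyl]-6-(3-methylbut-2-en-1-yl)chroman-4-one | CC(C)=CCc1cc(C2COc3cc(O[Si](C)(C)C(C)(C)C)c(CC=C(C)C)cc3C2=O)ccc1O[Si](C)(C)C(C)(C)C
F2 | step 7 | cis-(3R,4R)-7-(tert-butyldimethylsilyloxy)-3-[4-(tert-butyldimethylsilyloxy)-3-(3-methylbut-2-en-1-yl)phenyl]-6-(3-methylbut-2-en-1-yl)chroman-4-ol | CC(C)=CCc1cc([C@@H]2COc3cc(O[Si](C)(C)C(C)(C)C)c(CC=C(C)C)cc3[C@@H]2O)ccc1O[Si](C)(C)C(C)(C)C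
F3 | step 8 | rac-7-hydroxy-3-[4-hydroxy-3-(3-methylbut-2-en-1-yl)phenyl]-6-(3-methylbut-2-en-1-yl)chroman-4-one | CC(C)=CCc1cc(C2COc3cc(O)c(CC=C(C)C)cc3C2=O)ccc1O
F4 | step 8 | 4,7-bis(trimethylsilyloxy)-3-[4-(trimethylsilyloxy)-3-(3-methylbut-2-en-1-yl)phenyl]-6-(3-methylbut-2-en-1-yl)-2H-chromene | CC(C)=CCc1cc(C2=C(O[Si](C)(C)C)c3cc(CC=C(C)C)c(O[Si](C)(C)C)cc3OC2)ccc1O[Si](C)(C)C
F5 | step 8 | (3R)-7-(trimethylsilyloxy)-3-[4-(trimethylsilyloxy)-3-(3-methylbut-2-en-1-yl)phenyl]-6-(3-methylbut-2-en-1-yl)chroman-4-one | CC(C)=CCc1cc([C@@H]2COc3cc(O[Si](C)(C)C)c(CC=C(C)C)cc3C2=O)ccc1O[Si](C)(C)C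
F6 | step 1 | 7-hydroxy-6-(3-methylbut-2-en-1-yl)chroman-4-one | CC(C)=CCc1cc2C(=O)CCOc2cc1O
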